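**Strategy**

Everything rests on cutting the C2–C3 bond of ring C. C2 is an acetal-level carbon (bonded to O1, ring B and H) and C3–C4 is the enol carbon pair of the ring A aryl ketone, so the flavanone maps onto a 2-aryl-4-methylene-1,3-benzodioxine. A confined chiral Brønsted acid should ionise its C2–O3 bond and let the freed enol carbon attack the oxocarbenium carbon: one operation that forms C2–C3, closes ring C and sets the 2S centre from a racemic acetal. The precursor is the 7-O-silyl 8-prenyl enol acetal, built from a 3-prenyl-β-resorcylic acid and 2,2-dimethylchroman-6-carbaldehyde and methylenated at the lactone carbonyl.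

Key step: step 10

Remark: the target is read as the 2S flavanone; which antipode of the chiral acid gives 2S cannot be predicted, so the one used in step 10 is chosen by trial.

**Route**

Step 1
Reactants: 1 resorcinol
Product: 2 1,3-bis(methoxymethoxy)benzene
Conditions: MOMCl (2.5 equiv), i-Pr2NEt (3 equiv), CH2Cl2, 0 °C → rt
Reagents that add atoms: chloromethyl methyl ether, COCCl
Why: Williamson-type O-alkylation of both phenols by the reactive α-chloro ether should be clean under amine base and installs the two acetal ethers that direct the metalation of step 2.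

Step 2
Reactants: 2 1,3-bis(methoxymethoxy)benzene; 3 prenyl bromide
Product: 5 1,3-bis(methoxymethoxy)-2-(3-methylbut-2-enyl)benzene, via aryllithium 4 (not isolated)
Conditions: n-BuLi (1.1 equiv), THF, 0 °C → rt; copper iodide CuI (10 mol %), then 3, −78 °C → rt
Reagents that add atoms: none
Why: Directed ortho-metalation should occur at C2 between the two cooperating OMOM groups, and the copper-assisted aryl nucleophile should displace the primary allylic bromide at its unsubstituted terminus (SN2), which places the prenyl group between the two oxygens.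

Step 3
Reactants: 5 1,3-bis(methoxymethoxy)-2-(3-methylbut-2-enyl)benzene
Product: 6 2-(3-methylbut-2-enyl)benzene-1,3-diol
Conditions: conc. HCl (cat.), MeOH, rt → 40 °C
Reagents that add atoms: none
Why: Acid-catalysed acetal methanolysis (MOM cleavage) is much faster than protonation of the trisubstituted alkene at this acid strength and temperature, so the diol should be released without closure to a chroman.

Step 4
Reactants: 6 2-(3-methylbut-2-enyl)benzene-1,3-diol
Product: 8 2,4-dihydroxy-3-(3-methylbut-2-enyl)benzoic acid, via potassium carboxylate 7 (not isolated)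
Conditions: KHCO3 (4 equiv), CO2 (1 atm), glycerol, 120 °C; then cold 1 M HCl
Reagents that add atoms: carbon dioxide, O=C=O
Why: Kolbe–Schmitt carboxylation is facile for resorcinols because the phenoxide ring is doubly activated, and with C2 blocked the two remaining ortho positions are equivalent, so a single acid should form.

Step 5
Reactants: 8 2,4-dihydroxy-3-(3-methylbut-2-enyl)benzoic acid
Product: 10 4-(tert-butyldimethylsilyloxy)-2-hydroxy-3-(3-methylbut-2-enyl)benzoic acid, via silyl ester 9 (not isolated)
Conditions: TBSCl (2.2 equiv), imidazole (4 equiv), DMF, 0 °C → rt; then AcOH/THF/H2O, rt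
Reagents that add atoms: tert-butyldimethylsilyl chloride, CC(C)(C)[Si](C)(C)Cl
Why: Silylation with silyl chloride and imidazole should reach the carboxyl group and the open 4-OH but not the 2-OH, which is hydrogen-bonded to the carbonyl and flanked by the prenyl group, and dilute acetic acid then hydrolyses only the labile silyl ester.

Step 6
Reactants: 11 4-bromophenol; 12 isoprene
Product: 14 6-bromo-2,2-dimethylchroman, via ortho-prenylphenol 13 (not isolated)
Conditions: silver triflate AgOTf (5 mol %), ClCH2CH2Cl, rt → 40 °C
Reagents that add atoms: none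
Why: In this tandem Friedel–Crafts prenylation and hydroalkoxylation the dimethylallyl cation from isoprene can only attack ortho to the hydroxyl (para is blocked by bromine), and the phenol then adds to the prenyl alkene in the Markovnikov sense to close the 2,2-dimethylchroman.

Step 7
Reactants: 14 6-bromo-2,2-dimethylchroman
Product: 17 2,2-dimethylchroman-6-carbaldehyde, via aryllithium 15 (not isolated), via lithium hemiaminal alkoxide 16 (not isolated)
Conditions: n-BuLi (1.1 equiv), THF, −78 °C; DMF, −78 → 0 °C; 1 M HCl
Reagents that add atoms: N,N-dimethylformamide, CN(C)C=O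
Why: Bromine–lithium exchange followed by formylation with DMF (Bouveault aldehyde synthesis) is reliable for aryl bromides that carry only ether groups and fixes the aldehyde at C6, para to the ring oxygen.

Step 8
Reactants: 10 4-(tert-butyldimethylsilyloxy)-2-hydroxy-3-(3-methylbut-2-enyl)benzoic acid; 17 2,2-dimethylchroman-6-carbaldehyde
Product: 19 (2RS)-7-(tert-butyldimethylsilyloxy)-2-(2,2-dimethylchroman-6-yl)-8-(3-methylbut-2-enyl)-4H-1,3-benzodioxin-4-one, via bis-trimethylsilyl derivative 18 (not isolated)
Conditions: 10, HMDS, CH2Cl2, reflux, then evaporation; 17, TMSOTf (10 mol %), 2,6-di-tert-butyl-4-methylpyridine (20 mol %), CH2Cl2, −78 → −30 °C; pyridine quench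
Reagents that add atoms: none
Why: Silyl-transfer acetalisation, the standard way from hydroxy acids and aldehydes to 1,3-dioxan-4-ones, should close the cyclic acylal from the ortho silyloxy and silyl carboxylate groups with loss of hexamethyldisiloxane and without protic acid near the prenyl group; the acetal centre forms as a racemate, which is of no consequence.

Step 9
Reactants: 19 (2RS)-7-(tert-butyldimethylsilyloxy)-2-(2,2-dimethylchroman-6-yl)-8-(3-methylbut-2-enyl)-4H-1,3-benzodioxin-4-one
Product: 20 (2RS)-7-(tert-butyldimethylsilyloxy)-2-(2,2-dimethylchroman-6-yl)-4-methylene-8-(3-methylbut-2-enyl)-4H-1,3-benzodioxine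
Conditions: Cp2TiMe2 (2.5 equiv), toluene, 70 °C, dark; filtration through basic alumina (Et3N-doped eluent)
Reagents that add atoms: dimethyltitanocene Cp2TiMe2, C[Ti](C)(C1C=CC=C1)C1C=CC=C1
Why: Petasis methylenation converts ester and lactone carbonyls, those of 1,3-dioxan-4-ones included, into enol ethers through Cp2Ti=CH2 under neutral conditions that should leave the acetal carbon, the silyl ether and the trisubstituted alkene untouched.

Step 10
Reactants: 20 (2RS)-7-(tert-butyldimethylsilyloxy)-2-(2,2-dimethylchroman-6-yl)-4-methylene-8-(3-methylbut-2-enyl)-4H-1,3-benzodioxine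
Product: 22 (2S)-7-(tert-butyldimethylsilyloxy)-2-(2,2-dimethylchroman-6-yl)-8-(3-methylbut-2-enyl)chroman-4-one, via oxocarbenium enol ion pair 21 (not isolated)
Conditions: IDPi [imidodiphosphorimidate built from two like-configured 3,3'-bis(3,5-bis(trifluoromethyl)phenyl)-BINOL units, both phosphorus atoms carrying =N–SO2CF3] (5 mol %, the enantiomer that leads to the 2S flavanone), 5 Å MS, toluene, −40 °C; Et3N quench
Reagents that add atoms: none
Why: Proposed new method: the acid protonates the enol-ether oxygen O3 and the C2–O3 bond breaks, since the cation left at C2 is stabilised by O1 and by the para-oxygenated ring B, giving ion pair 21 in which the catalyst anion is hydrogen-bonded to the released aryl ketone enol; the enol carbon then bonds to C2 and proton loss returns the acid, a net [1,3] oxygen-to-carbon shift. The closest known reaction types are the Lewis acid promoted Petasis–Ferrier rearrangement of 4-methylene-1,3-dioxanes to tetrahydropyran-4-ones and Petasis–Ferrier-type rearrangements of cyclic vinyl acetals under chiral phosphoric acid catalysis; a benzo-fused enol acetal giving a chromanone is without precedent. Ring C closes in a 6-(enolendo)-endo-trig mode, the enol carbon adding across the C2=O1 oxocarbenium bond. The C2 stereocentre is controlled by the chiral anion, which blocks one face of the planar oxocarbenium while holding the enol through a hydrogen bond; because ionisation destroys the acetal centre, both enantiomers of 20 should converge on 22. The step needs C-attack of the enol to beat C-protonation of the enol ether with hydrolysis, Prins attack of the 8-prenyl alkene on C2 and intermolecular recombination: the enol is by far the stronger π-nucleophile, the ring A tether holds it within reach of C2 for a six-membered closure, ionisation at C2–O1 or return of the enol oxygen only regenerates 20, and sieves exclude water. The 7-O-silyl group keeps the phenol from adding to the prenyl group or to the cation, and the low temperature protects the product from acid-induced ring opening to the chalcone.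

Step 11
Reactants: 22 (2S)-7-(tert-butyldimethylsilyloxy)-2-(2,2-dimethylchroman-6-yl)-8-(3-methylbut-2-enyl)chroman-4-one
Product: 23 euchrenone a17
Conditions: TBAF/AcOH (1:1, 1.5 equiv), THF, 0 °C
Reagents that add atoms: none
Why: Fluoride cleaves the aryl silyl ether through the strong Si–F bond, and the acetic acid buffer suppresses base-induced opening of the flavanone to the chalcone, so the C2 configuration should be retained.

**Compound list**

1 | resorcinol (benzene-1,3-diol) | Oc1cccc(O)c1 | starting material
2 | 1,3-bis(methoxymethoxy)benzene | COCOc1cccc(OCOC)c1 | intermediate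
3 | prenyl bromide (1-bromo-3-methylbut-2-ene) | CC(C)=CCBr | starting material
4 | 2,6-bis(methoxymethoxy)phenyllithium | [Li]c1c(OCOC)cccc1OCOC | intermediate
5 | 1,3-bis(methoxymethoxy)-2-(3-methylbut-2-enyl)benzene | COCOc1cccc(OCOC)c1CC=C(C)C | intermediate
6 | 2-(3-methylbut-2-enyl)benzene-1,3-diol | CC(C)=CCc1c(O)cccc1O | intermediate
7 | potassium 2,4-dihydroxy-3-(3-methylbut-2-enyl)benzoate | CC(C)=CCc1c(O)ccc(C(=O)[O-])c1O.[K+] | intermediate
8 | 2,4-dihydroxy-3-(3-methylbut-2-enyl)benzoic acid | CC(C)=CCc1c(O)ccc(C(=O)O)c1O | intermediate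
9 | tert-butyldimethylsilyl 4-(tert-butyldimethylsilyloxy)-2-hydroxy-3-(3-methylbut-2-enyl)benzoate | CC(C)=CCc1c(O[Si](C)(C)C(C)(C)C)ccc(C(=O)O[Si](C)(C)C(C)(C)C)c1O | intermediate
10 | 4-(tert-butyldimethylsilyloxy)-2-hydroxy-3-(3-methylbut-2-enyl)benzoic acid | CC(C)=CCc1c(O[Si](C)(C)C(C)(C)C)ccc(C(=O)O)c1O | intermediate
11 | 4-bromophenol | Oc1ccc(Br)cc1 | starting material
12 | isoprene (2-methylbuta-1,3-diene) | C=CC(C)=C | starting material
13 | 4-bromo-2-(3-methylbut-2-enyl)phenol | CC(C)=CCc1cc(Br)ccc1O | intermediate
14 | 6-bromo-2,2-dimethylchroman | CC1(C)CCc2cc(Br)ccc2O1 | intermediate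
15 | (2,2-dimethylchroman-6-yl)lithium | [Li]c1ccc2c(c1)CCC(C)(C)O2 | intermediate
16 | lithium (RS)-(dimethylamino)(2,2-dimethylchroman-6-yl)methoxide | [Li]OC(N(C)C)c1ccc2c(c1)CCC(C)(C)O2 | intermediate
17 | 2,2-dimethylchroman-6-carbaldehyde | O=Cc1ccc2c(c1)CCC(C)(C)O2 | intermediate
18 | trimethylsilyl 4-(tert-butyldimethylsilyloxy)-3-(3-methylbut-2-enyl)-2-(trimethylsilyloxy)benzoate | CC(C)=CCc1c(O[Si](C)(C)C(C)(C)C)ccc(C(=O)O[Si](C)(C)C)c1O[Si](C)(C)C | intermediate
19 | (2RS)-7-(tert-butyldimethylsilyloxy)-2-(2,2-dimethylchroman-6-yl)-8-(3-methylbut-2-enyl)-4H-1,3-benzodioxin-4-one (racemic) | O=C1OC(c2ccc3c(c2)CCC(C)(C)O3)Oc2c(CC=C(C)C)c(O[Si](C)(C)C(C)(C)C)ccc21 | intermediate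
20 | (2RS)-7-(tert-butyldimethylsilyloxy)-2-(2,2-dimethylchroman-6-yl)-4-methylene-8-(3-methylbut-2-enyl)-4H-1,3-benzodioxine (racemic) | C=C1OC(c2ccc3c(c2)CCC(C)(C)O3)Oc2c(CC=C(C)C)c(O[Si](C)(C)C(C)(C)C)ccc21 | intermediate
21 | ring-opened aryloxocarbenium ion of 20 carrying the free aryl ketone enol, paired with the catalyst anion (cation shown) | C=C(O)c1ccc(O[Si](C)(C)C(C)(C)C)c(CC=C(C)C)c1[O+]=Cc1ccc2c(c1)CCC(C)(C)O2 | intermediate
22 | (2S)-7-(tert-butyldimethylsilyloxy)-2-(2,2-dimethylchroman-6-yl)-8-(3-methylbut-2-enyl)chroman-4-one | CC(C)=CCc1c(O[Si](C)(C)C(C)(C)C)ccc2c1O[C@H](c1ccc3c(c1)CCC(C)(C)O3)CC2=O | intermediate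
23 | euchrenone a17, (2S)-2-(2,2-dimethylchroman-6-yl)-7-hydroxy-8-(3-methylbut-2-enyl)chroman-4-one | CC(C)=CCc1c(O)ccc2c1O[C@H](c1ccc3c(c1)CCC(C)(C)O3)CC2=O | target

**Step count**

Total: 11 steps. Longest linear sequence: 9 steps (steps 1–5 and 8–11, from resorcinol); the aldehyde branch is steps 6 and 7.

**Steps most likely to fail**

1. Step 10 (Proposed new method). Ring closure may take place in a loosely paired cation with poor facial selectivity. The enol ether may be protonated at carbon and hydrolysed. The product may lose enantiopurity by acid-induced opening to the chalcone. Fallback with known chemistry: the C2 centre is set by asymmetric conjugate addition of an arylboronic acid to a chromone. Setting out from 20, PPTS in wet THF at rt should hydrolyse the enol acetal to 1-[4-(tert-butyldimethylsilyloxy)-2-hydroxy-3-(3-methylbut-2-enyl)phenyl]ethanone F1, with 17 recovered. DMF dimethyl acetal in toluene at 90 °C should give (E)-3-(dimethylamino)-1-[4-(tert-butyldimethylsilyloxy)-2-hydroxy-3-(3-methylbut-2-enyl)phenyl]prop-2-en-1-one F2. PPTS in toluene at 80 °C should close F2 to 7-(tert-butyldimethylsilyloxy)-8-(3-methylbut-2-enyl)-4H-chromen-4-one F3. In parallel, 14 is lithiated to 15 (n-BuLi, THF, −78 °C) and quenched with B(OiPr)3 and aqueous acid to give (2,2-dimethylchroman-6-yl)boronic acid F4. F3 and F4 are then joined with Pd(OCOCF3)2 (divalent palladium) and (R)-4-tert-butyl-2-(pyridin-2-yl)-4,5-dihydrooxazole (or its antipode, whichever delivers 2S), NH4PF6 and H2O in ClCH2CH2Cl at 60 °C. The fallback comes back to the route at 22.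

2. Step 8. Ring closure to the cyclic acylal may stall at open silyl acetal stages, or the cation formed at the phenolic oxygen may be captured by the neighbouring prenyl alkene. Fallback: the electrophile is changed to a preformed acetal and the unsilylated acid is used, so that the carboxyl group engages first. Setting out from 17, HC(OMe)3 and MeOH with catalytic PPTS should give 6-(dimethoxymethyl)-2,2-dimethylchroman F5. Acetal exchange of F5 with free hydroxy acid 10 (PPTS cat., toluene, 60 °C, 5 Å MS to take up methanol) should then close the ring. The fallback comes back to the route at 19.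

3. Step 4. The carboxylation may stop at an unfavourable equilibrium, or the acid may lose CO2 during hot or acidic isolation. Fallback: the carboxyl group is introduced by directed ortho-metalation before the phenols are unmasked. Setting out from 5, n-BuLi/TMEDA in THF at 0 °C should give 2,4-bis(methoxymethoxy)-3-(3-methylbut-2-enyl)phenyllithium F6. Quenching with CO2 should give 2,4-bis(methoxymethoxy)-3-(3-methylbut-2-enyl)benzoic acid F7. Catalytic conc. HCl in MeOH/THF at rt should then remove both MOM groups. The fallback bypasses steps 3 and 4 and comes back to the route at 8.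

**Further compounds**

F1 | step 10 | 1-[4-(tert-butyldimethylsilyloxy)-2-hydroxy-3-(3-methylbut-2-enyl)phenyl]ethanone | CC(=O)c1ccc(O[Si](C)(C)C(C)(C)C)c(CC=C(C)C)c1O
F2 | step 10 | (E)-3-(dimethylamino)-1-[4-(tert-butyldimethylsilyloxy)-2-hydroxy-3-(3-methylbut-2-enyl)phenyl]prop-2-en-1-one | CN(C)/C=C/C(=O)c1ccc(O[Si](C)(C)C(C)(C)C)c(CC=C(C)C)c1O
F3 | step 10 | 7-(tert-butyldimethylsilyloxy)-8-(3-methylbut-2-enyl)-4H-chromen-4-one | O=c1ccoc2c(CC=C(C)C)c(O[Si](C)(C)C(C)(C)C)ccc12
F4 | step 10 | (2,2-dimethylchroman-6-yl)boronic acid | OB(O)c1ccc2c(c1)CCC(C)(C)O2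
F5 | step 8 | 6-(dimethoxymethyl)-2,2-dimethylchroman | COC(OC)c1ccc2c(c1)CCC(C)(C)O2
F6 | step 4 | 2,4-bis(methoxymethoxy)-3-(3-methylbut-2-enyl)phenyllithium | [Li]c1ccc(OCOC)c(CC=C(C)C)c1OCOC
F7 | step 4 | 2,4-bis(methoxymethoxy)-3-(3-methylbut-2-enyl)benzoic acid | COCOc1ccc(C(=O)O)c(OCOC)c1CC=C(C)C
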